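**Plan**

- Retrosynthetic cuts, in order: the amide N–C1′ bond; the ring bond C1–C2 of the cyclohexenone (C1 = carbonyl carbon, C2 = alkene carbon bearing the side chain), after stepping the ketone back to a carbinol; the bond between C2 and the side-chain carbinol carbon Ca, which separates a serine-derived aldehyde from a terminal alkyne; in the acid, C2′–C3′ (Claisen) and C6′–C7′ (allylation).
- Enabling feature: ring C2 carries only Ca, the C3–H alkene carbon and the C1 carbonyl, and C1 sits next to the quaternary C6. C2=C3 therefore maps onto an alkyne, and a Z-alkenyl iodide at C2 can add to a non-enolisable C1 aldehyde to close the six-membered ring.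
- Forward order: the C16 acid is built linearly (steps 1–9); the acyclic C1–C6 chain is made and joined to the serine unit (steps 10–19); N,O-acetal opening, O-methylation and acylation follow (steps 20–23), so that nitrogen is already an amide before a ring ketone exists (a free amine three carbons from that ketone would close to a cyclic imine); the only ring closes in step 26, then oxidation and desilylation.
- Stereochemistry: C9′ from (S)-citronellol; C7′ by reagent-controlled allylboration; the 4′E alkene by Johnson–Claisen rearrangement; ring C4/C5 by (Z)-crotylboration; the N-bearing carbon Cb from (R)-Garner aldehyde; Ca by Felkin addition of the acetylide; the Z-iodide by trans-hydrostannation and iodination with retention.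

Key step: step 26

Remark: the target is read as (4E,7R,9S) in the acyl chain, S at Ca and R at Cb, and 4S,5R in the ring; the ring C1 carbinol made in the key step is carried as both epimers. Abbreviations: TBS = tert-butyldimethylsilyl, PMB = 4-methoxybenzyl, Boc = tert-butoxycarbonyl, Ipc = isopinocampheyl.

**Acid fragment**

Step 1
Reactants: 1 (S)-citronellol; 2 (E)-oct-4-ene
Product: 3 (3S)-3-methyldec-6-en-1-ol (E/Z mixture)
Conditions: second-generation Grubbs catalyst RuCl2(=CHPh)(H2IMes)(PCy3) (2 mol%), 2 (8 equiv), CH2Cl2, 40 °C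
Reagents that add atoms: none
Why: Olefin cross-metathesis should exchange the isopropylidene end of the prenyl-type alkene for a butylidene unit, driven by the excess of the symmetrical alkene, without touching the chiral-pool stereocentre.

Step 2
Reactants: 3 (3S)-3-methyldec-6-en-1-ol
Product: 4 (3S)-3-methyldecan-1-ol
Conditions: H2 (1 atm), Pd/C, EtOAc, rt
Reagents that add atoms: none
Why: Heterogeneous catalytic hydrogenation saturates the disubstituted alkene, so both geometric isomers converge.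

Step 3
Reactants: 4 (3S)-3-methyldecan-1-ol
Product: 5 (3S)-3-methyldecanal
Conditions: Dess–Martin periodinane, NaHCO3, CH2Cl2, 0 °C to rt
Reagents that add atoms: none
Why: Dess–Martin oxidation stops at the aldehyde, and the stereocentre is β to the carbonyl and cannot epimerise.

Step 4
Reactants: 5 (3S)-3-methyldecanal
Product: 7 (4S,6S)-6-methyltridec-1-en-4-ol, via borinate ester 6 (not isolated)
Conditions: (−)-Ipc2B(allyl) [from (+)-α-pinene], Et2O, −78 °C; then NaOH, H2O2, 0 °C to rt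
Reagents that add atoms: (−)-B-allyldiisopinocampheylborane, C=CCB([C@@H]1C[C@@H]2C[C@H]([C@H]1C)C2(C)C)[C@@H]1C[C@@H]2C[C@H]([C@H]1C)C2(C)C
Why: Brown allylboration through a chair-like six-membered transition state, in which the isopinocampheyl groups direct the allyl group to the Si face of the aldehyde, should set C7′ (4S in 7) under reagent control.

Step 5
Reactants: 7 (4S,6S)-6-methyltridec-1-en-4-ol
Product: 8 (4S,6S)-4-methoxy-6-methyltridec-1-ene
Conditions: NaH, MeI, THF, 0 °C to rt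
Reagents that add atoms: iodomethane, CI
Why: Williamson etherification of the sodium alkoxide with iodomethane does not involve the stereocentres.

Step 6
Reactants: 8 (4S,6S)-4-methoxy-6-methyltridec-1-ene
Product: 10 (3R,5S)-3-methoxy-5-methyldodecanal, via secondary ozonide 9 (not isolated)
Conditions: O3, CH2Cl2, −78 °C; then PPh3, −78 °C to rt
Reagents that add atoms: ozone, [O-][O+]=O
Why: Ozonolysis with reductive work-up cleaves the only alkene to the aldehyde, which is used crude so that methanol is not eliminated.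

Step 7
Reactants: 10 (3R,5S)-3-methoxy-5-methyldodecanal
Product: 11 (5R,7S)-5-methoxy-7-methyltetradec-1-en-3-ol (both C3 epimers)
Conditions: CH2=CHMgBr, THF, −78 to 0 °C
Reagents that add atoms: vinylmagnesium bromide, C=C[Mg]Br
Why: Grignard 1,2-addition gives the vinyl carbinol as an epimer mixture, which is harmless because this carbon becomes sp2 in the next step.

Step 8
Reactants: 11 (5R,7S)-5-methoxy-7-methyltetradec-1-en-3-ol
Product: 13 ethyl (4E,7R,9S)-7-methoxy-9-methylhexadec-4-enoate, via ketene acetal 12 (not isolated)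
Conditions: MeC(OEt)3, EtCO2H (cat.), 140 °C, ethanol distilled off
Reagents that add atoms: triethyl orthoacetate, CCOC(C)(OCC)OCC
Why: Johnson–Claisen rearrangement of the mixed ketene acetal through a chair transition state with the chain equatorial should form the C2′–C3′ bond and the E-configured C4′=C5′ alkene from either carbinol epimer.

Step 9
Reactants: 13 ethyl (4E,7R,9S)-7-methoxy-9-methylhexadec-4-enoate
Product: 14 (4E,7R,9S)-7-methoxy-9-methylhexadec-4-enoic acid
Conditions: LiOH·H2O, THF/MeOH/H2O, rt; then 1 M HCl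
Reagents that add atoms: lithium hydroxide (hydroxide oxygen), [Li+].[OH-]
Why: Saponification of the ethyl ester leaves the non-conjugated alkene in place.

**Head fragment**

Step 10
Reactants: 15 2,2-dimethylpropane-1,3-diol
Product: 16 3-[(4-methoxybenzyl)oxy]-2,2-dimethylpropan-1-ol
Conditions: NaH (1 equiv), 15 (3 equiv), THF/DMF, 0 °C; PMBCl, n-Bu4NI (cat.), rt
Reagents that add atoms: 4-methoxybenzyl chloride, COc1ccc(CCl)cc1
Why: Williamson etherification of the mono-alkoxide of the symmetrical diol, with the diol in excess to suppress the bis-ether.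

Step 11
Reactants: 16 3-[(4-methoxybenzyl)oxy]-2,2-dimethylpropan-1-ol
Product: 17 3-[(4-methoxybenzyl)oxy]-2,2-dimethylpropanal
Conditions: Dess–Martin periodinane, NaHCO3, CH2Cl2, 0 °C to rt
Reagents that add atoms: none
Why: Dess–Martin oxidation gives a neopentyl aldehyde that cannot enolise.

Step 12
Reactants: 17 3-[(4-methoxybenzyl)oxy]-2,2-dimethylpropanal; 18 (Z)-but-2-ene
Product: 21 (3R,4S)-1-[(4-methoxybenzyl)oxy]-2,2,4-trimethylhex-5-en-3-ol, via (Z)-crotyldiisopinocampheylborane 19 (not isolated), via borinate ester 20 (not isolated)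
Conditions: KOt-Bu, n-BuLi, THF, −78 to −45 °C; (+)-Ipc2BOMe [from (−)-α-pinene], −78 °C; BF3·OEt2; 17, −78 °C; then NaOH, H2O2, rt
Reagents that add atoms: none
Why: Brown crotylboration through a closed chair transition state turns the Z geometry into the syn relationship of the future ring C4 methyl and C5 oxygen, and the isopinocampheyl groups direct attack to the Re face of the aldehyde, which should give the 3R,4S isomer.

Step 13
Reactants: 21 (3R,4S)-1-[(4-methoxybenzyl)oxy]-2,2,4-trimethylhex-5-en-3-ol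
Product: 22 tert-butyl{[(3R,4S)-1-[(4-methoxybenzyl)oxy]-2,2,4-trimethylhex-5-en-3-yl]oxy}dimethylsilane
Conditions: TBSOTf, 2,6-lutidine, CH2Cl2, 0 °C
Reagents that add atoms: tert-butyldimethylsilyl triflate, CC(C)(C)[Si](C)(C)OS(=O)(=O)C(F)(F)F
Why: Silylation with the silyl triflate is chosen because the carbinol is flanked by a quaternary carbon.

Step 14
Reactants: 22 tert-butyl{[(3R,4S)-1-[(4-methoxybenzyl)oxy]-2,2,4-trimethylhex-5-en-3-yl]oxy}dimethylsilane
Product: 24 (2R,3R)-3-[(tert-butyldimethylsilyl)oxy]-5-[(4-methoxybenzyl)oxy]-2,4,4-trimethylpentanal, via vicinal diol 23 (not isolated)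
Conditions: OsO4 (2 mol%), NaIO4, 2,6-lutidine, dioxane/H2O (3:1), rt
Reagents that add atoms: sodium periodate (terminal oxidant whose oxygen reaches the substrate through OsO4), [Na+].[O-]I(=O)(=O)=O
Why: Lemieux–Johnson cleavage (dihydroxylation, then periodate glycol cleavage) is preferred to ozone because it spares the electron-rich PMB arene, and 2,6-lutidine keeps the medium near neutral so that the α-stereocentre is retained.

Step 15
Reactants: 24 (2R,3R)-3-[(tert-butyldimethylsilyl)oxy]-5-[(4-methoxybenzyl)oxy]-2,4,4-trimethylpentanal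
Product: 25 tert-butyl{[(3R,4S)-1-[(4-methoxybenzyl)oxy]-2,2,4-trimethylhex-5-yn-3-yl]oxy}dimethylsilane
Conditions: dimethyl (1-diazo-2-oxopropyl)phosphonate, K2CO3, MeOH, 0 °C to rt
Reagents that add atoms: dimethyl (1-diazo-2-oxopropyl)phosphonate, COP(=O)(OC)C(=[N+]=[N-])C(C)=O
Why: Seyferth–Gilbert homologation in the Ohira–Bestmann variant converts the aldehyde into the terminal alkyne under base mild enough to keep the α-methyl stereocentre.

Step 16
Reactants: 25 tert-butyl{[(3R,4S)-1-[(4-methoxybenzyl)oxy]-2,2,4-trimethylhex-5-yn-3-yl]oxy}dimethylsilane; 26 (R)-Garner aldehyde, tert-butyl (4R)-4-formyl-2,2-dimethyl-1,3-oxazolidine-3-carboxylate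
Product: 28 tert-butyl (4R)-4-[(1S,4S,5R)-5-[(tert-butyldimethylsilyl)oxy]-1-hydroxy-7-[(4-methoxybenzyl)oxy]-4,6,6-trimethylhept-2-yn-1-yl]-2,2-dimethyl-1,3-oxazolidine-3-carboxylate, via lithium acetylide 27 (not isolated)
Conditions: n-BuLi, THF, −78 °C; HMPA; 26, −78 °C
Reagents that add atoms: none
Why: Felkin–Anh (non-chelation) addition of the lithium acetylide to the α-amino aldehyde, favoured by HMPA, should set Ca anti to the nitrogen-bearing carbon (1S).

Step 17
Reactants: 28 propargylic alcohol (name as under step 16)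
Product: 29 tert-butyl (4R)-4-[(1R,2Z,4S,5R)-5-[(tert-butyldimethylsilyl)oxy]-1-hydroxy-7-[(4-methoxybenzyl)oxy]-4,6,6-trimethyl-2-(tributylstannyl)hept-2-en-1-yl]-2,2-dimethyl-1,3-oxazolidine-3-carboxylate
Conditions: Bu3SnH, [Cp*RuCl]4 (2.5 mol%), CH2Cl2, rt
Reagents that add atoms: tributyltin hydride, CCCC[SnH](CCCC)CCCC
Why: In this hydroxyl-directed ruthenium-catalysed trans-hydrostannation the free propargylic OH hydrogen-bonds to the chloride ligand, so tin goes to the proximal alkyne carbon and hydrogen trans to it, which gives the Z-alkenylstannane.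

Step 18
Reactants: 29 Z-alkenylstannane
Product: 30 tert-butyl (4R)-4-[(1R,2Z,4S,5R)-5-[(tert-butyldimethylsilyl)oxy]-1-hydroxy-2-iodo-7-[(4-methoxybenzyl)oxy]-4,6,6-trimethylhept-2-en-1-yl]-2,2-dimethyl-1,3-oxazolidine-3-carboxylate
Conditions: I2, CH2Cl2, 0 °C
Reagents that add atoms: iodine, II
Why: Iododestannylation (ipso substitution at the C–Sn bond) proceeds with retention of alkene geometry.

Step 19
Reactants: 30 Z-alkenyl iodide
Product: 31 tert-butyl (4R)-4-[(1R,2Z,4S,5R)-1,5-bis[(tert-butyldimethylsilyl)oxy]-2-iodo-7-[(4-methoxybenzyl)oxy]-4,6,6-trimethylhept-2-en-1-yl]-2,2-dimethyl-1,3-oxazolidine-3-carboxylate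
Conditions: TBSOTf, 2,6-lutidine, CH2Cl2, −78 to 0 °C
Reagents that add atoms: tert-butyldimethylsilyl triflate, CC(C)(C)[Si](C)(C)OS(=O)(=O)C(F)(F)F
Why: Silylation of the hindered allylic alcohol masks it against the later oxidations.

Step 20
Reactants: 31 bis-silyl ether
Product: 32 tert-butyl N-[(2R,3R,4Z,6S,7R)-3,7-bis[(tert-butyldimethylsilyl)oxy]-1-hydroxy-4-iodo-9-[(4-methoxybenzyl)oxy]-6,8,8-trimethylnon-4-en-2-yl]carbamate
Conditions: CSA (0.2 equiv), MeOH, 0 °C to rt
Reagents that add atoms: none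
Why: Acid-catalysed transacetalisation opens the N,O-isopropylidene acetal, which is much more labile than the two hindered secondary silyl ethers and the tert-butyl carbamate.

Step 21
Reactants: 32 N-Boc amino alcohol
Product: 33 tert-butyl N-[(2R,3R,4Z,6S,7R)-3,7-bis[(tert-butyldimethylsilyl)oxy]-4-iodo-1-methoxy-9-[(4-methoxybenzyl)oxy]-6,8,8-trimethylnon-4-en-2-yl]carbamate
Conditions: Me3OBF4, 1,8-bis(dimethylamino)naphthalene, CH2Cl2, 0 °C to rt
Reagents that add atoms: trimethyloxonium tetrafluoroborate, C[O+](C)C.F[B-](F)(F)F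
Why: O-Methylation with Meerwein's salt under non-basic conditions avoids the alkoxide that would attack the carbamate (oxazolidinone formation) or lead to N-methylation.

Step 22
Reactants: 33 N-Boc methyl ether
Product: 35 (2R,3R,4Z,6S,7R)-3,7-bis[(tert-butyldimethylsilyl)oxy]-4-iodo-1-methoxy-9-[(4-methoxybenzyl)oxy]-6,8,8-trimethylnon-4-en-2-amine, via trimethylsilyl carbamate 34 (not isolated)
Conditions: TMSOTf, 2,6-lutidine, CH2Cl2, 0 °C; then MeOH
Reagents that add atoms: none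
Why: Silyl-triflate-mediated cleavage of the tert-butyl carbamate goes through the silyl carbamate, which is methanolysed and loses CO2, under conditions that should leave the TBS and PMB ethers intact.

**Union and endgame**

Step 23
Reactants: 35 amine; 14 (4E,7R,9S)-7-methoxy-9-methylhexadec-4-enoic acid
Product: 36 (4E,7R,9S)-N-[(2R,3R,4Z,6S,7R)-3,7-bis[(tert-butyldimethylsilyl)oxy]-4-iodo-1-methoxy-9-[(4-methoxybenzyl)oxy]-6,8,8-trimethylnon-4-en-2-yl]-7-methoxy-9-methylhexadec-4-enamide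
Conditions: EDC·HCl, HOBt, i-Pr2NEt, CH2Cl2, 0 °C to rt
Reagents that add atoms: none
Why: Carbodiimide amide coupling through the HOBt ester fixes the nitrogen as an amide before the ring ketone exists, so no cyclic imine can form later.

Step 24
Reactants: 36 PMB ether amide
Product: 37 (4E,7R,9S)-N-[(2R,3R,4Z,6S,7R)-3,7-bis[(tert-butyldimethylsilyl)oxy]-9-hydroxy-4-iodo-1-methoxy-6,8,8-trimethylnon-4-en-2-yl]-7-methoxy-9-methylhexadec-4-enamide
Conditions: DDQ, CH2Cl2/pH 7 buffer (10:1), 0 °C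
Reagents that add atoms: none
Why: Oxidative PMB cleavage by hydride abstraction at the electron-rich benzylic position leaves the isolated alkene, the alkenyl iodide and the silyl ethers untouched.

Step 25
Reactants: 37 primary alcohol
Product: 38 (4E,7R,9S)-N-[(2R,3R,4Z,6S,7R)-3,7-bis[(tert-butyldimethylsilyl)oxy]-4-iodo-1-methoxy-6,8,8-trimethyl-9-oxonon-4-en-2-yl]-7-methoxy-9-methylhexadec-4-enamide
Conditions: Dess–Martin periodinane, NaHCO3, CH2Cl2, 0 °C to rt
Reagents that add atoms: none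
Why: Dess–Martin oxidation gives the aldehyde, whose α-carbon is quaternary and cannot enolise.

Step 26
Reactants: 38 Z-alkenyl iodide aldehyde
Product: 40 (4E,7R,9S)-N-[(1S,2R)-1-[(tert-butyldimethylsilyl)oxy]-1-[(3S,4R)-4-[(tert-butyldimethylsilyl)oxy]-6-hydroxy-3,5,5-trimethylcyclohex-1-en-1-yl]-3-methoxypropan-2-yl]-7-methoxy-9-methylhexadec-4-enamide (both epimers at the new ring carbinol), via alkenylchromium dichloride 39 (not isolated)
Conditions: CrCl2 (8 equiv), NiCl2 (0.1 equiv), degassed DMSO, rt, 0.005 M, slow addition of 38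
Reagents that add atoms: none
Why: Zerovalent nickel, formed from NiCl2 by divalent chromium, inserts into the C–I bond and hands the alkenyl group to chromium, which ends trivalent, and the alkenylchromium species adds to the tethered aldehyde; this is an intramolecular Nozaki–Hiyama–Kishi reaction, a Barbier-type alkenylation. The C1–C2 bond closes the cyclohexene in a 6-exo-trig mode, which is geometrically easy because the Z alkene holds C2 and the aldehyde-bearing chain at C3 on the same side. The only new stereocentre is the C1 carbinol; nothing controls it and nothing needs to, because both epimers give the same ketone in step 27. The step needs addition to the aldehyde only and retention of alkene geometry: the alkenylchromium reagent is weakly basic and carbonyl-selective, so the secondary amide, the methyl and silyl ethers and the isolated alkene should be tolerated and the neighbouring silyloxy group should not be eliminated, and insertion and transmetalation both proceed with retention. The aldehyde has no α-hydrogen and cannot enolise, and high dilution suppresses intermolecular coupling.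

Step 27
Reactants: 40 cyclohexenol (both epimers)
Product: 41 (4E,7R,9S)-N-[(1S,2R)-1-[(tert-butyldimethylsilyl)oxy]-1-[(3S,4R)-4-[(tert-butyldimethylsilyl)oxy]-3,5,5-trimethyl-6-oxocyclohex-1-en-1-yl]-3-methoxypropan-2-yl]-7-methoxy-9-methylhexadec-4-enamide
Conditions: Dess–Martin periodinane, NaHCO3, CH2Cl2, rt
Reagents that add atoms: none
Why: Dess–Martin oxidation of the allylic alcohol converges both epimers to the enone while the other hydroxyls are silylated.

Step 28
Reactants: 41 bis-silylated enone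
Product: 42 (4E,7R,9S)-N-[(1S,2R)-1-hydroxy-1-[(3S,4R)-4-hydroxy-3,5,5-trimethyl-6-oxocyclohex-1-en-1-yl]-3-methoxypropan-2-yl]-7-methoxy-9-methylhexadec-4-enamide (target)
Conditions: HF (48% aq.), MeCN, 0 °C to rt
Reagents that add atoms: none
Why: Acidic fluoride desilylation removes both TBS ethers without base, which should spare the β-hydroxy ketone (retro-aldol) and the carbinol next to the enone (elimination).

**Compound list**

1 | (S)-citronellol, (3S)-3,7-dimethyloct-6-en-1-ol | CC(C)=CCC[C@H](C)CCO | starting material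
2 | (E)-oct-4-ene | CCC/C=C/CCC | starting material
3 | (3S)-3-methyldec-6-en-1-ol (E/Z mixture) | CCCC=CCC[C@H](C)CCO | intermediate
4 | (3S)-3-methyldecan-1-ol | CCCCCCC[C@H](C)CCO | intermediate
5 | (3S)-3-methyldecanal | CCCCCCC[C@H](C)CC=O | intermediate
6 | (4S,6S)-6-methyltridec-1-en-4-yl diisopinocampheylborinate (Ipc from (+)-α-pinene; not isolated) | CCCCCCC[C@H](C)C[C@H](CC=C)OB([C@@H]1C[C@@H]2C[C@H]([C@H]1C)C2(C)C)[C@@H]1C[C@@H]2C[C@H]([C@H]1C)C2(C)C | intermediate
7 | (4S,6S)-6-methyltridec-1-en-4-ol | CCCCCCC[C@H](C)C[C@H](CC=C)O | intermediate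
8 | (4S,6S)-4-methoxy-6-methyltridec-1-ene | CCCCCCC[C@H](C)C[C@H](CC=C)OC | intermediate
9 | 3-[(2R,4S)-2-methoxy-4-methylundecyl]-1,2,4-trioxolane (not isolated) | CCCCCCC[C@H](C)C[C@H](CC1OCOO1)OC | intermediate
10 | (3R,5S)-3-methoxy-5-methyldodecanal | CCCCCCC[C@H](C)C[C@H](CC=O)OC | intermediate
11 | (5R,7S)-5-methoxy-7-methyltetradec-1-en-3-ol (both C3 epimers) | CCCCCCC[C@H](C)C[C@H](CC(O)C=C)OC | intermediate
12 | (5R,7S)-3-[(1-ethoxyethenyl)oxy]-5-methoxy-7-methyltetradec-1-ene (not isolated) | CCCCCCC[C@H](C)C[C@H](CC(OC(=C)OCC)C=C)OC | intermediate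
13 | ethyl (4E,7R,9S)-7-methoxy-9-methylhexadec-4-enoate | CCCCCCC[C@H](C)C[C@H](C/C=C/CCC(=O)OCC)OC | intermediate
14 | (4E,7R,9S)-7-methoxy-9-methylhexadec-4-enoic acid | CCCCCCC[C@H](C)C[C@H](C/C=C/CCC(=O)O)OC | intermediate
15 | 2,2-dimethylpropane-1,3-diol | OCC(C)(C)CO | starting material
16 | 3-[(4-methoxybenzyl)oxy]-2,2-dimethylpropan-1-ol | OCC(C)(C)COCc1ccc(OC)cc1 | intermediate
17 | 3-[(4-methoxybenzyl)oxy]-2,2-dimethylpropanal | O=CC(C)(C)COCc1ccc(OC)cc1 | intermediate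
18 | (Z)-but-2-ene | C/C=C\C | starting material
19 | (Z)-but-2-en-1-yl-diisopinocampheylborane (Ipc from (−)-α-pinene; not isolated) | C/C=C\CB([C@H]1C[C@H]2C[C@@H]([C@@H]1C)C2(C)C)[C@H]1C[C@H]2C[C@@H]([C@@H]1C)C2(C)C | intermediate
20 | (3R,4S)-1-[(4-methoxybenzyl)oxy]-2,2,4-trimethylhex-5-en-3-yl diisopinocampheylborinate (not isolated) | C=C[C@H](C)[C@@H](OB([C@H]1C[C@H]2C[C@@H]([C@@H]1C)C2(C)C)[C@H]1C[C@H]2C[C@@H]([C@@H]1C)C2(C)C)C(C)(C)COCc1ccc(OC)cc1 | intermediate
21 | (3R,4S)-1-[(4-methoxybenzyl)oxy]-2,2,4-trimethylhex-5-en-3-ol | C=C[C@H](C)[C@@H](O)C(C)(C)COCc1ccc(OC)cc1 | intermediate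
22 | tert-butyl{[(3R,4S)-1-[(4-methoxybenzyl)oxy]-2,2,4-trimethylhex-5-en-3-yl]oxy}dimethylsilane | C=C[C@H](C)[C@@H](O[Si](C)(C)C(C)(C)C)C(C)(C)COCc1ccc(OC)cc1 | intermediate
23 | (3S,4R)-4-[(tert-butyldimethylsilyl)oxy]-6-[(4-methoxybenzyl)oxy]-3,5,5-trimethylhexane-1,2-diol (both C2 epimers; not isolated) | OCC(O)[C@H](C)[C@@H](O[Si](C)(C)C(C)(C)C)C(C)(C)COCc1ccc(OC)cc1 | intermediate
24 | (2R,3R)-3-[(tert-butyldimethylsilyl)oxy]-5-[(4-methoxybenzyl)oxy]-2,4,4-trimethylpentanal | O=C[C@H](C)[C@@H](O[Si](C)(C)C(C)(C)C)C(C)(C)COCc1ccc(OC)cc1 | intermediate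
25 | tert-butyl{[(3R,4S)-1-[(4-methoxybenzyl)oxy]-2,2,4-trimethylhex-5-yn-3-yl]oxy}dimethylsilane | C#C[C@H](C)[C@@H](O[Si](C)(C)C(C)(C)C)C(C)(C)COCc1ccc(OC)cc1 | intermediate
26 | (R)-Garner aldehyde, tert-butyl (4R)-4-formyl-2,2-dimethyl-1,3-oxazolidine-3-carboxylate | CC(C)(C)OC(=O)N1[C@H](COC1(C)C)C=O | starting material
27 | {(3S,4R)-4-[(tert-butyldimethylsilyl)oxy]-6-[(4-methoxybenzyl)oxy]-3,5,5-trimethylhex-1-yn-1-yl}lithium (not isolated) | [Li]C#C[C@H](C)[C@@H](O[Si](C)(C)C(C)(C)C)C(C)(C)COCc1ccc(OC)cc1 | intermediate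
28 | tert-butyl (4R)-4-[(1S,4S,5R)-5-[(tert-butyldimethylsilyl)oxy]-1-hydroxy-7-[(4-methoxybenzyl)oxy]-4,6,6-trimethylhept-2-yn-1-yl]-2,2-dimethyl-1,3-oxazolidine-3-carboxylate | CC(C)(C)OC(=O)N1[C@H](COC1(C)C)[C@@H](O)C#C[C@H](C)[C@@H](O[Si](C)(C)C(C)(C)C)C(C)(C)COCc1ccc(OC)cc1 | intermediate
29 | tert-butyl (4R)-4-[(1R,2Z,4S,5R)-5-[(tert-butyldimethylsilyl)oxy]-1-hydroxy-7-[(4-methoxybenzyl)oxy]-4,6,6-trimethyl-2-(tributylstannyl)hept-2-en-1-yl]-2,2-dimethyl-1,3-oxazolidine-3-carboxylate | CC(C)(C)OC(=O)N1[C@H](COC1(C)C)[C@@H](O)/C([Sn](CCCC)(CCCC)CCCC)=C/[C@H](C)[C@@H](O[Si](C)(C)C(C)(C)C)C(C)(C)COCc1ccc(OC)cc1 | intermediate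
30 | tert-butyl (4R)-4-[(1R,2Z,4S,5R)-5-[(tert-butyldimethylsilyl)oxy]-1-hydroxy-2-iodo-7-[(4-methoxybenzyl)oxy]-4,6,6-trimethylhept-2-en-1-yl]-2,2-dimethyl-1,3-oxazolidine-3-carboxylate | CC(C)(C)OC(=O)N1[C@H](COC1(C)C)[C@@H](O)/C(I)=C/[C@H](C)[C@@H](O[Si](C)(C)C(C)(C)C)C(C)(C)COCc1ccc(OC)cc1 | intermediate
31 | tert-butyl (4R)-4-[(1R,2Z,4S,5R)-1,5-bis[(tert-butyldimethylsilyl)oxy]-2-iodo-7-[(4-methoxybenzyl)oxy]-4,6,6-trimethylhept-2-en-1-yl]-2,2-dimethyl-1,3-oxazolidine-3-carboxylate | CC(C)(C)OC(=O)N1[C@H](COC1(C)C)[C@@H](O[Si](C)(C)C(C)(C)C)/C(I)=C/[C@H](C)[C@@H](O[Si](C)(C)C(C)(C)C)C(C)(C)COCc1ccc(OC)cc1 | intermediate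
32 | tert-butyl N-[(2R,3R,4Z,6S,7R)-3,7-bis[(tert-butyldimethylsilyl)oxy]-1-hydroxy-4-iodo-9-[(4-methoxybenzyl)oxy]-6,8,8-trimethylnon-4-en-2-yl]carbamate | CC(C)(C)OC(=O)N[C@H](CO)[C@@H](O[Si](C)(C)C(C)(C)C)/C(I)=C/[C@H](C)[C@@H](O[Si](C)(C)C(C)(C)C)C(C)(C)COCc1ccc(OC)cc1 | intermediate
33 | tert-butyl N-[(2R,3R,4Z,6S,7R)-3,7-bis[(tert-butyldimethylsilyl)oxy]-4-iodo-1-methoxy-9-[(4-methoxybenzyl)oxy]-6,8,8-trimethylnon-4-en-2-yl]carbamate | CC(C)(C)OC(=O)N[C@H](COC)[C@@H](O[Si](C)(C)C(C)(C)C)/C(I)=C/[C@H](C)[C@@H](O[Si](C)(C)C(C)(C)C)C(C)(C)COCc1ccc(OC)cc1 | intermediate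
34 | trimethylsilyl N-[(2R,3R,4Z,6S,7R)-3,7-bis[(tert-butyldimethylsilyl)oxy]-4-iodo-1-methoxy-9-[(4-methoxybenzyl)oxy]-6,8,8-trimethylnon-4-en-2-yl]carbamate (not isolated) | C[Si](C)(C)OC(=O)N[C@H](COC)[C@@H](O[Si](C)(C)C(C)(C)C)/C(I)=C/[C@H](C)[C@@H](O[Si](C)(C)C(C)(C)C)C(C)(C)COCc1ccc(OC)cc1 | intermediate
35 | (2R,3R,4Z,6S,7R)-3,7-bis[(tert-butyldimethylsilyl)oxy]-4-iodo-1-methoxy-9-[(4-methoxybenzyl)oxy]-6,8,8-trimethylnon-4-en-2-amine | N[C@H](COC)[C@@H](O[Si](C)(C)C(C)(C)C)/C(I)=C/[C@H](C)[C@@H](O[Si](C)(C)C(C)(C)C)C(C)(C)COCc1ccc(OC)cc1 | intermediate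
36 | (4E,7R,9S)-N-[(2R,3R,4Z,6S,7R)-3,7-bis[(tert-butyldimethylsilyl)oxy]-4-iodo-1-methoxy-9-[(4-methoxybenzyl)oxy]-6,8,8-trimethylnon-4-en-2-yl]-7-methoxy-9-methylhexadec-4-enamide | CCCCCCC[C@H](C)C[C@H](C/C=C/CCC(=O)N[C@H](COC)[C@@H](O[Si](C)(C)C(C)(C)C)/C(I)=C/[C@H](C)[C@@H](O[Si](C)(C)C(C)(C)C)C(C)(C)COCc1ccc(OC)cc1)OC | intermediate
37 | (4E,7R,9S)-N-[(2R,3R,4Z,6S,7R)-3,7-bis[(tert-butyldimethylsilyl)oxy]-9-hydroxy-4-iodo-1-methoxy-6,8,8-trimethylnon-4-en-2-yl]-7-methoxy-9-methylhexadec-4-enamide | CCCCCCC[C@H](C)C[C@H](C/C=C/CCC(=O)N[C@H](COC)[C@@H](O[Si](C)(C)C(C)(C)C)/C(I)=C/[C@H](C)[C@@H](O[Si](C)(C)C(C)(C)C)C(C)(C)CO)OC | intermediate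
38 | (4E,7R,9S)-N-[(2R,3R,4Z,6S,7R)-3,7-bis[(tert-butyldimethylsilyl)oxy]-4-iodo-1-methoxy-6,8,8-trimethyl-9-oxonon-4-en-2-yl]-7-methoxy-9-methylhexadec-4-enamide | CCCCCCC[C@H](C)C[C@H](C/C=C/CCC(=O)N[C@H](COC)[C@@H](O[Si](C)(C)C(C)(C)C)/C(I)=C/[C@H](C)[C@@H](O[Si](C)(C)C(C)(C)C)C(C)(C)C=O)OC | intermediate
39 | alkenylchromium dichloride from 38 (C–I replaced by C–CrCl2, trivalent chromium, solvent ligands omitted; not isolated) | CCCCCCC[C@H](C)C[C@H](C/C=C/CCC(=O)N[C@H](COC)[C@@H](O[Si](C)(C)C(C)(C)C)/C([Cr](Cl)Cl)=C/[C@H](C)[C@@H](O[Si](C)(C)C(C)(C)C)C(C)(C)C=O)OC | intermediate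
40 | (4E,7R,9S)-N-[(1S,2R)-1-[(tert-butyldimethylsilyl)oxy]-1-[(3S,4R)-4-[(tert-butyldimethylsilyl)oxy]-6-hydroxy-3,5,5-trimethylcyclohex-1-en-1-yl]-3-methoxypropan-2-yl]-7-methoxy-9-methylhexadec-4-enamide (both epimers at the ring carbinol) | CCCCCCC[C@H](C)C[C@H](C/C=C/CCC(=O)N[C@H](COC)[C@@H](O[Si](C)(C)C(C)(C)C)C1=C[C@H](C)[C@@H](O[Si](C)(C)C(C)(C)C)C(C)(C)C1O)OC | intermediate
41 | (4E,7R,9S)-N-[(1S,2R)-1-[(tert-butyldimethylsilyl)oxy]-1-[(3S,4R)-4-[(tert-butyldimethylsilyl)oxy]-3,5,5-trimethyl-6-oxocyclohex-1-en-1-yl]-3-methoxypropan-2-yl]-7-methoxy-9-methylhexadec-4-enamide | CCCCCCC[C@H](C)C[C@H](C/C=C/CCC(=O)N[C@H](COC)[C@@H](O[Si](C)(C)C(C)(C)C)C1=C[C@H](C)[C@@H](O[Si](C)(C)C(C)(C)C)C(C)(C)C1=O)OC | intermediate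
42 | (4E,7R,9S)-N-[(1S,2R)-1-hydroxy-1-[(3S,4R)-4-hydroxy-3,5,5-trimethyl-6-oxocyclohex-1-en-1-yl]-3-methoxypropan-2-yl]-7-methoxy-9-methylhexadec-4-enamide | CCCCCCC[C@H](C)C[C@H](C/C=C/CCC(=O)N[C@H](COC)[C@@H](O)C1=C[C@H](C)[C@@H](O)C(C)(C)C1=O)OC | target

**Count and risks**

Total step count: 28. Longest linear sequence: 19 steps (steps 10–28, from 2,2-dimethylpropane-1,3-diol); the acid branch (steps 1–9) joins at step 23.

Steps most likely to fail:

1. Step 26. What may go wrong: protonation of the alkenylchromium intermediate (net loss of iodine) may outrun its addition to the hindered neopentyl aldehyde, or nickel insertion into the crowded C–I bond may stall. Fallback, setting out from 38 and returning at 41: the aldehyde is oxidised (NaClO2, NaH2PO4, 2-methylbut-2-ene, t-BuOH/H2O) to the carboxylic acid F1, which is condensed with MeNHOMe·HCl (EDC·HCl, HOBt, i-Pr2NEt) to the N-methoxy-N-methylamide F2. After deprotonation of the amide N–H with LiN(SiMe3)2, t-BuLi (2 equiv, THF, −78 °C) effects iodine–lithium exchange, and the alkenyllithium acylates itself on the tethered Weinreb amide (6-exo-trig, chelated tetrahedral intermediate). Aqueous work-up should then release enone 41 directly, so step 27 is skipped.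

2. Step 20. What may go wrong: cleavage or migration of the allylic silyl ether under the acid needed to open the N,O-acetal. Fallback, setting out from 30 and returning at 33: the acetal is methanolysed (CSA, MeOH) before any allylic silyl ether is present, giving the N-Boc amino diol F3. The primary hydroxyl is then methylated selectively (Me3OBF4, 1.1 equiv, 1,8-bis(dimethylamino)naphthalene, CH2Cl2, 0 °C; the secondary hydroxyl is shielded by the iodoalkene and the carbamate-bearing carbon) to the methyl ether F4, and silylation (TBSOTf, 2,6-lutidine, −78 °C) gives 33.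

3. Step 12. What may go wrong: slow addition to the neopentyl aldehyde with erosion of facial selectivity, or loss of the Z geometry of the crotylmetal before boron capture. Fallback, setting out from 17 and returning at 24: Evans syn-aldol addition of the dibutylboron enolate of purchased (R)-4-benzyl-3-propionyl-1,3-oxazolidin-2-one (Bu2BOTf, i-Pr2NEt, CH2Cl2, −78 to 0 °C) to 17 gives the syn-aldol adduct F5 (Zimmerman–Traxler transition state under auxiliary control, 2R,3R). Silylation (TBSOTf, 2,6-lutidine) gives the silyl ether F6, reductive removal of the auxiliary (LiBH4, MeOH, THF, 0 °C) the primary alcohol F7, and Dess–Martin oxidation aldehyde 24, so steps 13 and 14 are skipped.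

**Further compounds**

F1 | step 26 | (3R,4S,5Z,7R,8R)-3,7-bis[(tert-butyldimethylsilyl)oxy]-6-iodo-9-methoxy-8-{[(4E,7R,9S)-7-methoxy-9-methylhexadec-4-enoyl]amino}-2,2,4-trimethylnon-5-enoic acid | CCCCCCC[C@H](C)C[C@H](C/C=C/CCC(=O)N[C@H](COC)[C@@H](O[Si](C)(C)C(C)(C)C)/C(I)=C/[C@H](C)[C@@H](O[Si](C)(C)C(C)(C)C)C(C)(C)C(O)=O)OC
F2 | step 26 | N-methoxy-N-methylamide of F1 | CCCCCCC[C@H](C)C[C@H](C/C=C/CCC(=O)N[C@H](COC)[C@@H](O[Si](C)(C)C(C)(C)C)/C(I)=C/[C@H](C)[C@@H](O[Si](C)(C)C(C)(C)C)C(C)(C)C(=O)N(C)OC)OC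
F3 | step 20 | tert-butyl N-[(2R,3R,4Z,6S,7R)-7-[(tert-butyldimethylsilyl)oxy]-1,3-dihydroxy-4-iodo-9-[(4-methoxybenzyl)oxy]-6,8,8-trimethylnon-4-en-2-yl]carbamate | CC(C)(C)OC(=O)N[C@H](CO)[C@@H](O)/C(I)=C/[C@H](C)[C@@H](O[Si](C)(C)C(C)(C)C)C(C)(C)COCc1ccc(OC)cc1
F4 | step 20 | tert-butyl N-[(2R,3R,4Z,6S,7R)-7-[(tert-butyldimethylsilyl)oxy]-3-hydroxy-4-iodo-1-methoxy-9-[(4-methoxybenzyl)oxy]-6,8,8-trimethylnon-4-en-2-yl]carbamate | CC(C)(C)OC(=O)N[C@H](COC)[C@@H](O)/C(I)=C/[C@H](C)[C@@H](O[Si](C)(C)C(C)(C)C)C(C)(C)COCc1ccc(OC)cc1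
F5 | step 12 | (4R)-4-benzyl-3-[(2R,3R)-3-hydroxy-5-[(4-methoxybenzyl)oxy]-2,4,4-trimethylpentanoyl]-1,3-oxazolidin-2-one | O=C1OC[C@@H](Cc2ccccc2)N1C(=O)[C@H](C)[C@@H](O)C(C)(C)COCc1ccc(OC)cc1
F6 | step 12 | (4R)-4-benzyl-3-[(2R,3R)-3-[(tert-butyldimethylsilyl)oxy]-5-[(4-methoxybenzyl)oxy]-2,4,4-trimethylpentanoyl]-1,3-oxazolidin-2-one | O=C1OC[C@@H](Cc2ccccc2)N1C(=O)[C@H](C)[C@@H](O[Si](C)(C)C(C)(C)C)C(C)(C)COCc1ccc(OC)cc1
F7 | step 12 | (2S,3R)-3-[(tert-butyldimethylsilyl)oxy]-5-[(4-methoxybenzyl)oxy]-2,4,4-trimethylpentan-1-ol | OC[C@H](C)[C@@H](O[Si](C)(C)C(C)(C)C)C(C)(C)COCc1ccc(OC)cc1
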